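Read the north run at 0.833 min: 11.8% of the starting material has become target, so you have a start rate of 0.142 min⁻¹ as a fraction of the charge. Held for 6.0 min, that rate would give 85.2%, and the question is how much of this the slowing takes away.

| flask | starting material | reagent | free catalyst | remark | time |
|---|---|---|---|---|---|
| north | 0.050 M | 1.5 equiv | 0.5 mol% | run made earlier |  |
| south-east | 0.050 M | 1.5 equiv | 0.25 mol% | run made earlier |  |
| west | 0.050 M | 1.5 equiv | 0.38 mol% | run made earlier |  |
| north-east | 0.10 M | 1.5 equiv | 0.5 mol% | run made earlier |  |
| grey | 0.050 M (fed, over 4.80 min) | 1.50 equiv | 0.5 mol% | a stirred flask in which starting material is dosed at a steady rate over 4.80 min without added volume, worked up at 6.0 min | 6.0 min |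
| ochre | 0.050 M | 1.50 equiv | 0.5 mol% | a single well-mixed tank run continuously and read at steady state, 6.0 min in it on average |  |
| green | 0.050 M | 1.50 equiv (fed, over 4.80 min) | 0.5 mol% | a stirred flask in which reagent is dosed at a steady rate over 4.80 min without added volume, worked up at 6.0 min | 6.0 min |
| blue | 0.050 M | 1.50 equiv | 0.5 mol% | a closed flask charged with all of it at once and left for 6.0 min | 6.0 min |

| run | time / min | target / % |
|---|---|---|
| north | 0.333 | 4.8 |
| north | 0.833 | 11.8 |
| north | 1.50 | 20.1 |
| north | 2.50 | 32.4 |
| north | 4.00 | 48.9 |
| south-east | 0.667 | 5.1 |
| south-east | 1.33 | 9.6 |
| south-east | 2.00 | 14.0 |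
| south-east | 3.00 | 20.8 |
| south-east | 4.00 | 26.8 |
| west | 0.667 | 6.9 |
| west | 1.33 | 14.4 |
| west | 2.00 | 21.3 |
| west | 3.00 | 29.5 |
| west | 4.00 | 39.3 |
| north-east | 0.333 | 7.6 |
| north-east | 0.833 | 18.2 |
| north-east | 1.50 | 31.8 |
| north-east | 2.50 | 49.0 |
| north-east | 4.00 | 69.0 |

(each reading ± 0.5 percentage points)

- the stated concentrations are those of everything mixed, before any reaction; amounts are the same in each set-up
- the numbers in the tables scatter by 0.5 percentage points (one standard deviation)
- the feed brings no volume worth counting
- the earlier runs were made in a closed, stirred flask

1. the set-up with the highest amount of target at the outlet or at the end, in percent of the starting material put in ("none" if the first two lie within 2 percentage points) (grey / ochre / green / blue / none)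
2. amount of target at the outlet or at the end, in percent of the starting material put in, grey
3. amount of target at the outlet or at the end, in percent of the starting material put in, ochre
4. amount of target at the outlet or at the end, in percent of the starting material put in, green
5. amount of target at the outlet or at the end, in percent of the starting material put in, blue

Take the catalyst first. The readings at 3.00 min in south-east, 1.50 min in north and 2.00 min in west have nearly the same product of loading and time, and they give 20.8%, 20.1% and 21.3%. Within the scatter, then, loading simply multiplies the rate. At doubled concentration, north-east reads 18.2% at 0.833 min, which is a factor of 1.54 over north, so the turnover of each catalyst grows with concentration at an order of about 0.625.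

Now the slowing within north. Between 2.50 min and 4.00 min the rate is 0.110 min⁻¹, a factor of 0.775 on the start. Around 40.6% conversion, starting material stands at 59.4% of its charge and reagent at 72.9% of its own, so the rate, as read, has fallen less than starting material, while these readings scatter too much to set it against reagent. The runs cannot part the two partners. I count on starting material, which falls further.

My quantity is the clock: the logarithm of charged over remaining starting material, per minute, a pseudo-first-order constant. North at 4.00 min gives 0.168 min⁻¹, up from 0.150 min⁻¹ at 1.50 min. Since it speeds up, I take the 63.5% it gives for blue as a low estimate.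

The forecast says 49.5% for grey, 54% for ochre, 51% for green and 65.5% for blue, so blue is best. It reads the runs differently from me, as “first order in reagent and nearly zero order in starting material”.

The flasks give 47.1% for grey, 52.6% for ochre, 54.9% for green and 64.7% for blue, so blue leads green by 9.8 percentage points.

    catalyst intermediate A → catalyst intermediate B (k = 4.80 s⁻¹)
    catalyst intermediate C → free catalyst + target (k = 2.90 s⁻¹)
    starting material + catalyst intermediate B ⇌ catalyst intermediate C (K = 19.0 M⁻¹, k = 27.0 M⁻¹ s⁻¹)
    reagent + free catalyst → catalyst intermediate A (k = 39.0 M⁻¹ s⁻¹)

At 6.00 min blue holds 73.0% of its catalyst as catalyst intermediate B, the resting state, which is the form that meets starting material. Grey ends with 53% of its starting material, so its clock ran at 0.106 min⁻¹, a factor of 0.632 on north's 0.168 min⁻¹. The neighbouring flask is grey with 1.2 mol% of free catalyst, which raises the loading by a factor of 2.40. Multiplying the clock by that factor leaves 21.7% of the starting material. That flask gave 79.0% of target, with 21% of the starting material left.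

(The numbers in the tables stem from a simulated flask with made-up constants; noise was put on by code.)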